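**Strategy.** The resorcinol ring is not bought but built: its oxygens on C1' and C3' and its lone carbon substituent on C5' are the pattern of a 5-substituted cyclohexane-1,3-dione. That dione is cut at C4'–C5' and C2'–C3' into dimethyl malonate and an E-enone, (R,E)-6-(benzyloxy)henicos-3-en-2-one, which already holds the C2 carbinol centre (set by Noyori hydrogenation) as a base- and acid-stable benzyl ether. One pot of conjugate addition, Claisen ring closure, saponification and decarboxylation turns the acyclic enone into the six-membered dione; bromination–dehydrobromination then aromatises it and hydrogenolysis frees the alcohol.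

Key step: step 6

Assumption: 1,3-dicarbonyl compounds (3, 12–16) are drawn in one tautomeric form although they exist as enols or enolates in the flask, and ring stereocentres that are erased later (in 11–13 and 16) are left undefined.

**Route**

Step 1
Reactants: 1 palmitoyl chloride; 2 Meldrum's acid
Product: 4 methyl 3-oxooctadecanoate, via acyl Meldrum's acid 3 (not isolated)
Conditions: pyridine (2 equiv), CH2Cl2, 0 °C to rt; then MeOH, reflux
Reagents that add atoms: methanol, CO
Why: Pyridine-mediated C-acylation of Meldrum's acid gives enol 3, and its methanolysis opens the dioxanedione with loss of acetone and CO2 to leave the β-keto ester (the Meldrum's acid route to β-keto esters).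

Step 2
Reactants: 4 methyl 3-oxooctadecanoate
Product: 5 methyl (R)-3-hydroxyoctadecanoate
Conditions: H2 (50 atm), RuCl2[(R)-BINAP] (cat.), MeOH, 50 °C
Reagents that add atoms: none
Why: Noyori asymmetric hydrogenation, in which the β-keto ester chelates ruthenium through both carbonyls and the (R)-BINAP ligand directs hydride to the ketone face that gives the (R)-carbinol, the same sense as in the reduction of methyl acetoacetate to methyl (R)-3-hydroxybutanoate.

Step 3
Reactants: 5 methyl (R)-3-hydroxyoctadecanoate
Product: 6 methyl (R)-3-(benzyloxy)octadecanoate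
Conditions: BnOC(=NH)CCl3 (1.5 equiv), TfOH (cat.), cyclohexane/CH2Cl2, 0 °C to rt
Reagents that add atoms: benzyl 2,2,2-trichloroacetimidate, N=C(OCc1ccccc1)C(Cl)(Cl)Cl
Why: Acid-catalysed O-benzylation with a trichloroacetimidate avoids the alkoxide that would cause retro-aldol cleavage or β-elimination of a β-hydroxy ester, and it leaves the C3–O bond and hence the configuration untouched.

Step 4
Reactants: 6 methyl (R)-3-(benzyloxy)octadecanoate
Product: 7 (R)-3-(benzyloxy)octadecanal
Conditions: iBu2AlH (DIBAL-H, 1.1 equiv), CH2Cl2, −78 °C; MeOH, then aq KNaC4H4O6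
Reagents that add atoms: none
Why: Partial reduction of an ester with DIBAL-H, in which the tetrahedral aluminium hemiacetal, held at −78 °C and by chelation to the β-benzyloxy oxygen, does not collapse until the quench, so that reduction stops at the aldehyde.

Step 5
Reactants: 7 (R)-3-(benzyloxy)octadecanal; 8 1-(triphenylphosphoranylidene)propan-2-one
Product: 9 (R,E)-6-(benzyloxy)henicos-3-en-2-one
Conditions: toluene, 80 °C
Reagents that add atoms: none
Why: Wittig olefination with a ketone-stabilised ylide, which is reliably E-selective and too weakly basic to eliminate benzyl alcohol from the β-benzyloxy aldehyde.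

Step 6
Reactants: 9 (R,E)-6-(benzyloxy)henicos-3-en-2-one; 10 dimethyl malonate
Product: 14 5-[(R)-2-(benzyloxy)heptadecyl]cyclohexane-1,3-dione, via Michael adduct 11 (not isolated), via cyclic keto ester 12 (not isolated), via keto acid 13 (not isolated)
Conditions: 10 (1.3 equiv), NaOMe (1.2 equiv), MeOH/THF, 0 °C, slow addition of 9, then reflux; aq NaOH, reflux; aq HCl to pH 1, 70 °C
Reagents that add atoms: none
Why: Sodium dimethyl malonate, preformed with the malonate in slight excess so that almost no free methoxide remains, adds in a Michael reaction to C4 of enone 9 (the future ring carbon C5') and gives 11, forming C4'–C5'. On heating, the methyl ketone of 11 is enolised at its methyl carbon and attacks one malonate ester carbonyl in a Claisen condensation, a 6-(enolendo)-exo-trig closure that forms C2'–C3', closes the only new ring and is pulled forward by deprotonation of the vinylogous acid 12. Hydroxide then saponifies the remaining ester, and acidification with warming decarboxylates β-keto acid 13 to dione 14; the whole sequence is the classical route from enones and malonates to 5-substituted cyclohexane-1,3-diones. No new stereocentre survives, because the ring carbons that are stereogenic in 11–13 are erased or become non-stereogenic in 14, while the existing C2 centre is a benzyl ether inert to alkoxide, hot hydroxide and hot acid. The selectivity required is conjugate addition ahead of deprotonation of 9 at its γ-carbon (which would expel benzyloxide by vinylogous E1cB elimination) and ahead of 1,2-addition; the soft, weakly basic malonate anion and the addition of 9 at 0 °C before any heating should secure it.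

Step 7
Reactants: 14 5-[(R)-2-(benzyloxy)heptadecyl]cyclohexane-1,3-dione
Product: 17 5-[(R)-2-(benzyloxy)heptadecyl]benzene-1,3-diol, via 2-bromodione 15 (not isolated), via 4-bromodione 16 (not isolated)
Conditions: Br2 (1.0 equiv), DMF, 0 °C; then 80–100 °C, N2
Reagents that add atoms: none
Why: Halogenation–dehydrohalogenation aromatisation of a cyclohexane-1,3-dione, in which the enol is brominated at C2 (15), the HBr formed equilibrates bromine to C4 (16), and loss of HBr across C4–C5 on heating gives cyclohex-4-ene-1,3-dione, which tautomerises to the resorcinol, while the benzyl ether and the remote stereocentre are not touched by one equivalent of bromine in DMF.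

Step 8
Reactants: 17 5-[(R)-2-(benzyloxy)heptadecyl]benzene-1,3-diol
Product: 18 5-[(R)-2-hydroxyheptadecyl]benzene-1,3-diol
Conditions: H2 (1 atm), 10% Pd/C, EtOAc/EtOH, rt
Reagents that add atoms: none
Why: Catalytic hydrogenolysis cleaves only the benzylic C–O bond of the ether, so that the C2–O bond and the (R) configuration are retained, and the resorcinol ring is not reduced at ambient pressure and temperature.

**Compound list**

1 | palmitoyl chloride (hexadecanoyl chloride) | CCCCCCCCCCCCCCCC(=O)Cl | starting material
2 | Meldrum's acid (2,2-dimethyl-1,3-dioxane-4,6-dione) | CC1(C)OC(=O)CC(=O)O1 | starting material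
3 | 5-(1-hydroxyhexadecylidene)-2,2-dimethyl-1,3-dioxane-4,6-dione (acyl Meldrum's acid) | CCCCCCCCCCCCCCCC(O)=C1C(=O)OC(C)(C)OC1=O | intermediate
4 | methyl 3-oxooctadecanoate | CCCCCCCCCCCCCCCC(=O)CC(=O)OC | intermediate
5 | methyl (R)-3-hydroxyoctadecanoate | CCCCCCCCCCCCCCC[C@@H](O)CC(=O)OC | intermediate
6 | methyl (R)-3-(benzyloxy)octadecanoate | CCCCCCCCCCCCCCC[C@@H](OCc1ccccc1)CC(=O)OC | intermediate
7 | (R)-3-(benzyloxy)octadecanal | CCCCCCCCCCCCCCC[C@@H](OCc1ccccc1)CC=O | intermediate
8 | 1-(triphenylphosphoranylidene)propan-2-one | CC(=O)C=P(c1ccccc1)(c1ccccc1)c1ccccc1 | starting material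
9 | (R,E)-6-(benzyloxy)henicos-3-en-2-one | CCCCCCCCCCCCCCC[C@@H](OCc1ccccc1)C/C=C/C(C)=O | intermediate
10 | dimethyl malonate | COC(=O)CC(=O)OC | starting material
11 | dimethyl 2-[(6R)-6-(benzyloxy)-2-oxohenicosan-4-yl]malonate (both C4 epimers) | CCCCCCCCCCCCCCC[C@@H](OCc1ccccc1)CC(CC(C)=O)C(C(=O)OC)C(=O)OC | intermediate
12 | methyl 6-[(R)-2-(benzyloxy)heptadecyl]-2,4-dioxocyclohexane-1-carboxylate | CCCCCCCCCCCCCCC[C@@H](OCc1ccccc1)CC1CC(=O)CC(=O)C1C(=O)OC | intermediate
13 | 6-[(R)-2-(benzyloxy)heptadecyl]-2,4-dioxocyclohexane-1-carboxylic acid | CCCCCCCCCCCCCCC[C@@H](OCc1ccccc1)CC1CC(=O)CC(=O)C1C(=O)O | intermediate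
14 | 5-[(R)-2-(benzyloxy)heptadecyl]cyclohexane-1,3-dione | CCCCCCCCCCCCCCC[C@@H](OCc1ccccc1)CC1CC(=O)CC(=O)C1 | intermediate
15 | 5-[(R)-2-(benzyloxy)heptadecyl]-2-bromocyclohexane-1,3-dione | CCCCCCCCCCCCCCC[C@@H](OCc1ccccc1)CC1CC(=O)C(Br)C(=O)C1 | intermediate
16 | 5-[(R)-2-(benzyloxy)heptadecyl]-4-bromocyclohexane-1,3-dione | CCCCCCCCCCCCCCC[C@@H](OCc1ccccc1)CC1CC(=O)CC(=O)C1Br | intermediate
17 | 5-[(R)-2-(benzyloxy)heptadecyl]benzene-1,3-diol | CCCCCCCCCCCCCCC[C@@H](OCc1ccccc1)Cc1cc(O)cc(O)c1 | intermediate
18 | 5-[(R)-2-hydroxyheptadecyl]benzene-1,3-diol | CCCCCCCCCCCCCCC[C@@H](O)Cc1cc(O)cc(O)c1 | target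

**Summary**

Total step count: 8. Longest linear sequence: 8 steps (1 to 18).

**Steps most likely to fail**

Step 6. The enone may be deprotonated at its γ-carbon and lose benzyloxide by vinylogous elimination, or the Michael addition may reverse during the hot Claisen stage, so that the acceptor is drained before the ring closes. The fallback moves the acidic methyl ketone from the acceptor to the donor. It sets out from aldehyde 7, which on Wittig olefination with methyl (triphenylphosphoranylidene)acetate in toluene at 80 °C should give methyl (R,E)-5-(benzyloxy)icos-2-enoate F1, a much less γ-acidic acceptor. Methyl acetoacetate and NaOMe in refluxing MeOH would then add through the acetoacetate α-carbon to give dimethyl 2-acetyl-3-[(R)-2-(benzyloxy)heptadecyl]pentanedioate F2. F2 is not isolated and should close by Claisen condensation of its acetyl methyl onto the chain ester. This gives the same cyclic keto ester, so the route is rejoined at 12, which is saponified and decarboxylated to 14 as in step 6.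

Step 7. The resorcinol may be brominated on the ring as fast as it forms, leaving part of the dione unoxidised, or bromine may fail to migrate from C2 to C4 so that dehydrobromination stalls. The fallback aromatises without bromine and caps one oxygen in the same operation. It sets out from dione 14, which with iodine in refluxing MeOH (vinylogous methyl ester formation, α'-iodination, loss of HI) should give 3-[(R)-2-(benzyloxy)heptadecyl]-5-methoxyphenol F3. BBr3 in CH2Cl2 at −78 to 0 °C would then cleave the aryl methyl ether and the benzyl ether together. The route is rejoined at target 18, and step 8 is not needed.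

Step 4. The aluminium hemiacetal may collapse before the quench and lead to over-reduction, or the β-benzyloxy aldehyde may lose benzyl alcohol by β-elimination while it is handled. The fallback sets out from ester 6, which with LiAlH4 in THF at 0 °C should give (R)-3-(benzyloxy)octadecan-1-ol F4. Oxidation with Dess–Martin periodinane and NaHCO3 in CH2Cl2, followed by addition of ylide 8 to the same flask, would olefinate the aldehyde without isolating it. The route is rejoined at enone 9.

**Further compounds**

F1 | step 6 | methyl (R,E)-5-(benzyloxy)icos-2-enoate | CCCCCCCCCCCCCCC[C@@H](OCc1ccccc1)C/C=C/C(=O)OC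
F2 | step 6 | dimethyl 2-acetyl-3-[(R)-2-(benzyloxy)heptadecyl]pentanedioate | CCCCCCCCCCCCCCC[C@@H](OCc1ccccc1)CC(CC(=O)OC)C(C(C)=O)C(=O)OC
F3 | step 7 | 3-[(R)-2-(benzyloxy)heptadecyl]-5-methoxyphenol | CCCCCCCCCCCCCCC[C@@H](OCc1ccccc1)Cc1cc(O)cc(OC)c1
F4 | step 4 | (R)-3-(benzyloxy)octadecan-1-ol | CCCCCCCCCCCCCCC[C@@H](OCc1ccccc1)CCO
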